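**Retrosynthetic overview**
1. Drimane numbering is used: ring A = C1–C5/C10, ring B = C5–C10, C4 = CMe2, side chain C11→C19, then the arene. The hydroquinone is unmasked and C12–OH sulfated last. C16–C17 comes from a B-alkyl Suzuki coupling with vinyl iodide 32. C11–C12 and the C12 carbinol come from lithiation–borylation of carbamate 21 with the 9-BBN adduct of drima-7,9(11)-diene 16.
2. 16 ⇒ enone 15 ⇒ decalol 11. The C9 oxygen is the handle for the C8 methyl group, the C7=C8 bond and C11.
3. Key disconnection: both carbocycles of 10 arise in one Lewis-acid cascade from the open-chain epoxy diene 9. Ring B closes first (C5–C10), ring A second (C3–C4); the arene ring is bought.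
4. Enabling feature: the quaternary CMe2 carbon C4 of ring A is an exocyclic substituent of ring B at C5, so C4–C5 can be carried as a prenyl double bond (C5=C4Me2). When C5 bonds to C10 the charge is forced onto C4. The arm C1–C2=C3 on the same C10 then holds the vinylsilane carbon C3 in six-ring reach of C4.
5. 9 ⇒ symmetric 2,8-dimethylnona-2,7-diene 3 by allylic oxidation, asymmetric epoxidation (the source of all decalin stereochemistry), alkynylation and semihydrogenation.

Key step: step 6

Assumption: the sulfate half-esters 35–37 are written in the protonated form used for the target. In the flask they are pyridinium or sodium salts, and the final material is brought to the acid form by a short pass through a cold H+ exchange resin.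

Step 1
Reactants: 1 propane-1,3-diyl bis(4-methylbenzenesulfonate); 2 (2-methylprop-1-en-1-yl)magnesium bromide (2.5 equiv)
Product: 3 2,8-dimethylnona-2,7-diene
Conditions: Li2CuCl4 (5 mol%), THF, −20 °C to rt
Reagents that add atoms: none
Why: Copper-catalysed sp3–sp2 Grignard cross-coupling of a primary tosylate should run at both identical ends without halogen–metal exchange, and no stereocentre is involved.

Step 2
Reactants: 3 2,8-dimethylnona-2,7-diene
Product: 4 (2E)-2,8-dimethylnona-2,7-dien-1-ol
Conditions: SeO2 (cat.), t-BuOOH (0.6 equiv), salicylic acid (cat.), CH2Cl2, 0 °C to rt; unreacted 3 recycled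
Reagents that add atoms: tert-butyl hydroperoxide, CC(C)(C)OO (oxygen atom, passed on by catalytic SeO2, O=[Se]=O)
Why: Riley-type allylic oxidation (ene reaction then [2,3]-shift) hydroxylates the E-methyl group of a trisubstituted alkene, and because both ends of 3 are identical a deficit of oxidant should give the mono-alcohol with E geometry.

Step 3
Reactants: 4 (2E)-2,8-dimethylnona-2,7-dien-1-ol
Product: 5 [(2S,3S)-2-methyl-3-(5-methylhex-4-en-1-yl)oxiran-2-yl]methanol
Conditions: Ti(Oi-Pr)4 (cat.), L-(+)-diethyl tartrate (cat.), t-BuOOH, 4 Å MS, CH2Cl2, −20 °C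
Reagents that add atoms: tert-butyl hydroperoxide, CC(C)(C)OO
Why: Katsuki–Sharpless asymmetric epoxidation touches only the allylic-alcohol alkene and, with L-(+)-tartrate on an E-2-methyl-2-alkenol, should deliver oxygen to the face that gives the (2S,3S)-epoxide, which sets both epoxide centres (C9 and C10).

Step 4
Reactants: 5 [(2S,3S)-2-methyl-3-(5-methylhex-4-en-1-yl)oxiran-2-yl]methanol; 6 lithium (trimethylsilyl)acetylide
Product: 8 (2S,3S)-2-methyl-3-(5-methylhex-4-en-1-yl)-2-[3-(trimethylsilyl)prop-2-yn-1-yl]oxirane, via epoxy triflate 7 (not isolated)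
Conditions: Tf2O, 2,6-lutidine, CH2Cl2, −78 °C; then 6, THF–DMPU, −78 to −20 °C
Reagents that add atoms: trifluoromethanesulfonic anhydride, O=S(=O)(OS(=O)(=O)C(F)(F)F)C(F)(F)F (its atoms stay only in 7)
Why: SN2 displacement of a primary epoxy triflate by a lithium acetylide at low temperature should outrun epoxide opening in the absence of a Lewis acid, and neither stereocentre is touched.

Step 5
Reactants: 8 (2S,3S)-2-methyl-3-(5-methylhex-4-en-1-yl)-2-[3-(trimethylsilyl)prop-2-yn-1-yl]oxirane
Product: 9 (2S,3S)-2-methyl-3-(5-methylhex-4-en-1-yl)-2-[(2Z)-3-(trimethylsilyl)prop-2-en-1-yl]oxirane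
Conditions: H2 (1 atm), Lindlar catalyst, quinoline, hexane, rt
Reagents that add atoms: none
Why: Lindlar semihydrogenation adds H2 syn to the silyl alkyne to give the Z-vinylsilane and should leave the trisubstituted alkene and the epoxide alone.

Step 6
Reactants: 9 (2S,3S)-2-methyl-3-(5-methylhex-4-en-1-yl)-2-[(2Z)-3-(trimethylsilyl)prop-2-en-1-yl]oxirane
Product: 10 (1S,4aS,8aS)-5,5,8a-trimethyl-1,2,3,4,4a,5,8,8a-octahydronaphthalen-1-ol (trans-decalin, 9β-equatorial OH, C2=C3)
Conditions: MeAlCl2 (1.5 equiv), CH2Cl2 (high dilution), −78 °C; aqueous work-up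
Reagents that add atoms: none
Why: MeAlCl2 binds the epoxide oxygen, the C10–O bond at the tertiary methyl-bearing carbon loosens and the CH end (C5) of the prenyl double bond attacks C10 from the rear, which closes ring B and puts the charge on the exocyclic CMe2 carbon C4; C4 is then attacked by the silicon-bearing carbon C3 of the Z-vinylsilane arm on C10, and the β-silyl cation at C2 loses the silyl group to chloride, which closes ring A with a C2=C3 double bond. The closest known reaction types are the MeAlCl2-promoted epoxide-initiated cation–olefin polycyclisation and the vinylsilane-terminated cationic cyclisation in its endocyclic mode. Ring B closes 6-endo-tet at the epoxide and 6-exo-trig at the alkene through a chair, and ring A closes 6-endo-trig at the vinylsilane. C10 is set by stereospecific inversion at the epoxide carbon made in step 3, the E-derived epoxide placing its methyl group axial and the C1 arm equatorial; C5 is set by the chair in which the developing CMe2 cation is equatorial, so that the two arms that become ring A are both equatorial and the fusion is trans; C9 keeps its C–O bond and ends as the equatorial alcohol. The step needs attack at C10 and not 5-exo attack at C9, which the tertiary against secondary cation character of the Lewis-acid-bound trisubstituted epoxide secures; it needs bonding at C3 and not at C2, which the β-silicon effect and the Z geometry secure; and it needs capture of the C4 cation before proton loss, which the six-membered reach, the low temperature and the non-basic, proton-scavenging methylaluminium reagent favour.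

Step 7
Reactants: 10 (1S,4aS,8aS)-5,5,8a-trimethyl-1,2,3,4,4a,5,8,8a-octahydronaphthalen-1-ol
Product: 11 (1S,4aS,8aS)-5,5,8a-trimethyldecahydronaphthalen-1-ol
Conditions: H2 (1 atm), 10% Pd/C, EtOAc, rt
Reagents that add atoms: none
Why: Heterogeneous catalytic hydrogenation saturates the only C=C bond of the molecule (cis-disubstituted) and creates no stereocentre.

Step 8
Reactants: 11 (1S,4aS,8aS)-5,5,8a-trimethyldecahydronaphthalen-1-ol
Product: 12 (4aS,8aS)-5,5,8a-trimethyloctahydronaphthalen-1(2H)-one
Conditions: TPAP (5 mol%), NMO, 4 Å MS, CH2Cl2, rt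
Reagents that add atoms: none
Why: Ley–Griffith oxidation converts the hindered secondary alcohol into the C9 ketone under neutral conditions, and C5 and C10 cannot epimerise.

Step 9
Reactants: 12 (4aS,8aS)-5,5,8a-trimethyloctahydronaphthalen-1(2H)-one
Product: 13 (2R,4aS,8aS)-2,5,5,8a-tetramethyloctahydronaphthalen-1(2H)-one (equatorial 8α-methyl)
Conditions: LDA, THF, −78 °C; MeI, −78 to 0 °C
Reagents that add atoms: iodomethane, CI
Why: Lithium enolate alkylation can occur only at C8 because the other α-carbon (C10) is quaternary, the methyl group should enter anti to the axial C10 methyl and end equatorial, and this centre is erased in step 10.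

Step 10
Reactants: 13 (2R,4aS,8aS)-2,5,5,8a-tetramethyloctahydronaphthalen-1(2H)-one
Product: 15 (4aS,8aS)-2,5,5,8a-tetramethyl-4a,5,6,7,8,8a-hexahydronaphthalen-1(4H)-one, via silyl enol ether 14 (not isolated)
Conditions: TMSOTf, Et3N, CH2Cl2, 0 °C; then Pd(OAc)2 (1 equiv), MeCN, rt
Reagents that add atoms: trimethylsilyl trifluoromethanesulfonate, C[Si](C)(C)OS(=O)(=O)C(F)(F)F (its atoms stay only in 14)
Why: Saegusa–Ito oxidation works here because only one silyl enol ether is possible and β-hydride elimination from the ring CH2 (C7) should give the conjugated endocyclic C7=C8 enone.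

Step 11
Reactants: 15 (4aS,8aS)-2,5,5,8a-tetramethyl-4a,5,6,7,8,8a-hexahydronaphthalen-1(4H)-one
Product: 16 drima-7,9(11)-diene, (4aS,8aS)-2,5,5,8a-tetramethyl-1-methylidene-1,4,4a,5,6,7,8,8a-octahydronaphthalene
Conditions: Ph3PCH3Br, KOt-Bu, toluene, 90 °C
Reagents that add atoms: methyltriphenylphosphonium bromide, C[P+](c1ccccc1)(c1ccccc1)c1ccccc1.[Br-]
Why: Wittig methylenation with the smallest ylide under hot alkoxide conditions is the standard answer to hindered ketones, and 15 has no α-hydrogen that could be lost irreversibly.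

Step 12
Reactants: 17 (4S)-4-benzyl-3-propanoyl-1,3-oxazolidin-2-one; 18 3-iodoprop-1-ene
Product: 19 (4S)-4-benzyl-3-[(2R)-2-methylpent-4-enoyl]-1,3-oxazolidin-2-one
Conditions: NaHMDS, THF, −78 °C; then 18
Reagents that add atoms: none
Why: Evans asymmetric alkylation, in which the chelated Z-enolate is attacked on the face opposite the benzyl group, sets the (R)-methyl centre (C13).

Step 13
Reactants: 19 (4S)-4-benzyl-3-[(2R)-2-methylpent-4-enoyl]-1,3-oxazolidin-2-one
Product: 20 (2R)-2-methylpent-4-en-1-ol
Conditions: LiBH4, MeOH (1 equiv), Et2O, 0 °C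
Reagents that add atoms: none
Why: Reductive cleavage of the N-acyl oxazolidinone with LiBH4 attacks the exocyclic carbonyl and should not epimerise the α-centre.

Step 14
Reactants: 20 (2R)-2-methylpent-4-en-1-ol
Product: 21 (2R)-2-methylpent-4-en-1-yl N,N-diisopropylcarbamate
Conditions: i-Pr2NCOCl, Et3N, CH2Cl2, reflux
Reagents that add atoms: N,N-diisopropylcarbamoyl chloride, CC(C)N(C(C)C)C(=O)Cl
Why: O-Carbamoylation of a primary alcohol installs the directing and leaving group for the asymmetric deprotonation without touching C13.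

Step 15
Reactants: 16 drima-7,9(11)-diene; 21 (2R)-2-methylpent-4-en-1-yl N,N-diisopropylcarbamate
Product: 26 (2R,3R)-3-methyl-1-[(1S,4aS,8aS)-2,5,5,8a-tetramethyl-1,4,4a,5,6,7,8,8a-octahydronaphthalen-1-yl]hex-5-en-2-ol, via primary borane 22 (not isolated), via lithio carbamate 23 (not isolated), via ate complex 24 (not isolated), via secondary borane 25 (not isolated)
Conditions: 16, 9-BBN (1.0 equiv), THF, 50 °C; 21, s-BuLi, (+)-sparteine, Et2O, −78 °C; combine at −78 °C, then rt; NaOH, H2O2, 0 °C
Reagents that add atoms: 9-borabicyclo[3.3.1]nonane, [H]B1C2CCCC1CCC2 (only in 22, 24, 25); sec-butyllithium, [Li]C(C)CC (Li only in 23, 24); hydrogen peroxide, OO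
Why: Hydroboration followed by lithiation–borylation: 9-BBN should add to the terminal carbon of the exocyclic methylene from the α-face, away from the axial C10 methyl (sets C9 with H α), (+)-sparteine-directed deprotonation should give the (R)-α-lithio carbamate, which is borylated with retention, the primary C11 group migrates from boron to carbon with inversion as the carbamate leaves, and oxidation with retention delivers the (12R)-alcohol next to the untouched (13R)-methyl centre, any material from the minor enantiomer of 16 being removed here as a diastereomer.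

Step 16
Reactants: 27 (2,5-dimethoxyphenyl)methanol
Product: 28 2-(bromomethyl)-1,4-dimethoxybenzene
Conditions: PBr3, Et2O, 0 °C
Reagents that add atoms: phosphorus tribromide, BrP(Br)Br
Why: Bromination of an electron-rich benzylic alcohol with PBr3 is a simple substitution with no stereochemical issue.

Step 17
Reactants: 28 2-(bromomethyl)-1,4-dimethoxybenzene; 29 prop-1-yn-1-ylmagnesium bromide
Product: 30 2-(but-2-yn-1-yl)-1,4-dimethoxybenzene
Conditions: CuBr·SMe2 (10 mol%), THF, 0 °C to rt
Reagents that add atoms: none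
Why: Copper-catalysed coupling of an alkynyl Grignard reagent with a benzylic bromide has only one site of attack, so no allene isomer can form.

Step 18
Reactants: 30 2-(but-2-yn-1-yl)-1,4-dimethoxybenzene
Product: 32 2-[(2E)-3-iodobut-2-en-1-yl]-1,4-dimethoxybenzene, via alkenylzirconocene 31 (not isolated)
Conditions: Cp2Zr(H)Cl (1.5 equiv), THF, rt to 40 °C; I2, 0 °C
Reagents that add atoms: chlorido(hydrido)zirconocene, [H][Zr](Cl)(C1C=CC=C1)C1C=CC=C1 (Zr part only in 31); iodine, II
Why: Hydrozirconation–iodination adds H and Zr syn, the slight excess of reagent should equilibrate zirconium to the less hindered methyl-bearing alkyne carbon, and iodinolysis with retention gives the E-iodide that carries the geometry of C17=C18.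

Step 19
Reactants: 26 (2R,3R)-3-methyl-1-[(1S,4aS,8aS)-2,5,5,8a-tetramethyl-1,4,4a,5,6,7,8,8a-octahydronaphthalen-1-yl]hex-5-en-2-ol; 32 2-[(2E)-3-iodobut-2-en-1-yl]-1,4-dimethoxybenzene
Product: 34 (2R,3R,7E)-9-(2,5-dimethoxyphenyl)-3,7-dimethyl-1-[(1S,4aS,8aS)-2,5,5,8a-tetramethyl-1,4,4a,5,6,7,8,8a-octahydronaphthalen-1-yl]non-7-en-2-ol, via bis-boron adduct 33 (not isolated)
Conditions: 9-BBN (2.2 equiv), THF, rt; then 32, Pd(dppf)Cl2 (5 mol%), AsPh3, Cs2CO3, DMF–H2O, rt
Reagents that add atoms: 9-borabicyclo[3.3.1]nonane, [H]B1C2CCCC1CCC2 (its atoms stay only in 33)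
Why: B-alkyl Suzuki–Miyaura coupling: 9-BBN hydroborates only the terminal alkene (the second equivalent is parked on the hydroxyl group and hydrolysed later), and the coupling keeps the E geometry of the vinyl iodide.

Step 20
Reactants: 34 (2R,3R,7E)-9-(2,5-dimethoxyphenyl)-3,7-dimethyl-1-[(1S,4aS,8aS)-2,5,5,8a-tetramethyl-1,4,4a,5,6,7,8,8a-octahydronaphthalen-1-yl]non-7-en-2-ol
Product: 35 hydrogen sulfate of 34 (O-sulfated at C12)
Conditions: SO3·pyridine, pyridine, rt
Reagents that add atoms: sulfur trioxide–pyridine complex, [O-]S(=O)(=O)[n+]1ccccc1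
Why: O-Sulfation with SO3·pyridine reacts at the only free hydroxyl group with retention at C12 and is too mild to sulfonate the arene or attack the alkenes.

Step 21
Reactants: 35 hydrogen sulfate of 34
Product: 37 target, via quinone sulfate 36 (not isolated)
Conditions: (NH4)2Ce(NO3)6, MeCN–H2O, 0 °C, short contact; extraction (EtOAc–n-BuOH); aq Na2S2O4, rt
Reagents that add atoms: water, O (the two quinone oxygens)
Why: Cerium(IV) oxidative demethylation of a 1,4-dimethoxyarene to the benzoquinone followed by dithionite reduction frees the hydroquinone under cold, brief and then neutral conditions that a secondary alkyl sulfate and trisubstituted alkenes should survive.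

**Compound list**
1 | propane-1,3-diyl bis(4-methylbenzenesulfonate) | Cc1ccc(cc1)S(=O)(=O)OCCCOS(=O)(=O)c1ccc(C)cc1 | starting material
2 | (2-methylprop-1-en-1-yl)magnesium bromide | CC(C)=C[Mg]Br | starting material
3 | 2,8-dimethylnona-2,7-diene | CC(C)=CCCCC=C(C)C | intermediate
4 | (2E)-2,8-dimethylnona-2,7-dien-1-ol | CC(C)=CCCC/C=C(\C)CO | intermediate
5 | [(2S,3S)-2-methyl-3-(5-methylhex-4-en-1-yl)oxiran-2-yl]methanol | CC(C)=CCCC[C@@H]1O[C@@]1(C)CO | intermediate
6 | lithium (trimethylsilyl)acetylide | [Li]C#C[Si](C)(C)C | starting material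
7 | [(2S,3S)-2-methyl-3-(5-methylhex-4-en-1-yl)oxiran-2-yl]methyl trifluoromethanesulfonate | CC(C)=CCCC[C@@H]1O[C@@]1(C)COS(=O)(=O)C(F)(F)F | intermediate (not isolated)
8 | (2S,3S)-2-methyl-3-(5-methylhex-4-en-1-yl)-2-[3-(trimethylsilyl)prop-2-yn-1-yl]oxirane | CC(C)=CCCC[C@@H]1O[C@@]1(C)CC#C[Si](C)(C)C | intermediate
9 | (2S,3S)-2-methyl-3-(5-methylhex-4-en-1-yl)-2-[(2Z)-3-(trimethylsilyl)prop-2-en-1-yl]oxirane | CC(C)=CCCC[C@@H]1O[C@@]1(C)C/C=C\[Si](C)(C)C | intermediate
10 | (1S,4aS,8aS)-5,5,8a-trimethyl-1,2,3,4,4a,5,8,8a-octahydronaphthalen-1-ol | C1CC[C@H]2C(C)(C)C=CC[C@]2(C)[C@H]1O | intermediate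
11 | (1S,4aS,8aS)-5,5,8a-trimethyldecahydronaphthalen-1-ol | C1CC[C@H]2C(C)(C)CCC[C@]2(C)[C@H]1O | intermediate
12 | (4aS,8aS)-5,5,8a-trimethyloctahydronaphthalen-1(2H)-one | C1CC[C@H]2C(C)(C)CCC[C@]2(C)C1=O | intermediate
13 | (2R,4aS,8aS)-2,5,5,8a-tetramethyloctahydronaphthalen-1(2H)-one | C[C@@H]1CC[C@H]2C(C)(C)CCC[C@]2(C)C1=O | intermediate
14 | trimethyl{[(4aS,8aS)-2,5,5,8a-tetramethyl-3,4,4a,5,6,7,8,8a-octahydronaphthalen-1-yl]oxy}silane | CC=1CC[C@H]2C(C)(C)CCC[C@]2(C)C=1O[Si](C)(C)C | intermediate (not isolated)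
15 | (4aS,8aS)-2,5,5,8a-tetramethyl-4a,5,6,7,8,8a-hexahydronaphthalen-1(4H)-one | CC1=CC[C@H]2C(C)(C)CCC[C@]2(C)C1=O | intermediate
16 | drima-7,9(11)-diene | CC1=CC[C@H]2C(C)(C)CCC[C@]2(C)C1=C | intermediate
17 | (4S)-4-benzyl-3-propanoyl-1,3-oxazolidin-2-one | CCC(=O)N1[C@@H](Cc2ccccc2)COC1=O | starting material
18 | 3-iodoprop-1-ene | C=CCI | starting material
19 | (4S)-4-benzyl-3-[(2R)-2-methylpent-4-enoyl]-1,3-oxazolidin-2-one | C=CC[C@@H](C)C(=O)N1[C@@H](Cc2ccccc2)COC1=O | intermediate
20 | (2R)-2-methylpent-4-en-1-ol | C=CC[C@@H](C)CO | intermediate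
21 | (2R)-2-methylpent-4-en-1-yl N,N-diisopropylcarbamate | CC(C)N(C(C)C)C(=O)OC[C@H](C)CC=C | intermediate
22 | 9-(drim-7-en-11-yl)-9-borabicyclo[3.3.1]nonane | CC1=CC[C@H]2C(C)(C)CCC[C@]2(C)[C@H]1CB3C4CCCC3CCC4 | intermediate (not isolated)
23 | (1R,2R)-1-lithio-2-methylpent-4-en-1-yl N,N-diisopropylcarbamate (sparteine complex) | [Li][C@@H](OC(=O)N(C(C)C)C(C)C)[C@H](C)CC=C | intermediate (not isolated)
24 | lithium borate from 22 and 23 | [Li+].CC1=CC[C@H]2C(C)(C)CCC[C@]2(C)[C@H]1C[B-]3(C4CCCC3CCC4)[C@@H](OC(=O)N(C(C)C)C(C)C)[C@H](C)CC=C | intermediate (not isolated)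
25 | secondary borane after 1,2-migration (boron on C12) | CC1=CC[C@H]2C(C)(C)CCC[C@]2(C)[C@H]1C[C@@H](B3C4CCCC3CCC4)[C@H](C)CC=C | intermediate (not isolated)
26 | (2R,3R)-3-methyl-1-[(1S,4aS,8aS)-2,5,5,8a-tetramethyl-1,4,4a,5,6,7,8,8a-octahydronaphthalen-1-yl]hex-5-en-2-ol | CC1=CC[C@H]2C(C)(C)CCC[C@]2(C)[C@H]1C[C@@H](O)[C@H](C)CC=C | intermediate
27 | (2,5-dimethoxyphenyl)methanol | COc1ccc(OC)c(CO)c1 | starting material
28 | 2-(bromomethyl)-1,4-dimethoxybenzene | COc1ccc(OC)c(CBr)c1 | intermediate
29 | prop-1-yn-1-ylmagnesium bromide | CC#C[Mg]Br | starting material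
30 | 2-(but-2-yn-1-yl)-1,4-dimethoxybenzene | COc1ccc(OC)c(CC#CC)c1 | intermediate
31 | (E)-alkenyl(chlorido)zirconocene from 30 | COc1ccc(OC)c(C/C=C(\C)[Zr](Cl)(C2C=CC=C2)C2C=CC=C2)c1 | intermediate (not isolated)
32 | 2-[(2E)-3-iodobut-2-en-1-yl]-1,4-dimethoxybenzene | COc1ccc(OC)c(C/C=C(\C)I)c1 | intermediate
33 | C16-(9-BBN) adduct of 26 with the C12 oxygen as its 9-BBN borinate | CC1=CC[C@H]2C(C)(C)CCC[C@]2(C)[C@H]1C[C@@H](OB3C4CCCC3CCC4)[C@H](C)CCCB3C4CCCC3CCC4 | intermediate (not isolated)
34 | (2R,3R,7E)-9-(2,5-dimethoxyphenyl)-3,7-dimethyl-1-[(1S,4aS,8aS)-2,5,5,8a-tetramethyl-1,4,4a,5,6,7,8,8a-octahydronaphthalen-1-yl]non-7-en-2-ol | CC1=CC[C@H]2C(C)(C)CCC[C@]2(C)[C@H]1C[C@@H](O)[C@H](C)CCC/C(C)=C/Cc1cc(OC)ccc1OC | intermediate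
35 | hydrogen sulfate of 34 | CC1=CC[C@H]2C(C)(C)CCC[C@]2(C)[C@H]1C[C@@H](OS(=O)(=O)O)[C@H](C)CCC/C(C)=C/Cc1cc(OC)ccc1OC | intermediate
36 | 1,4-benzoquinone form of the target (sulfate in place) | CC1=CC[C@H]2C(C)(C)CCC[C@]2(C)[C@H]1C[C@@H](OS(=O)(=O)O)[C@H](C)CCC/C(C)=C/CC1=CC(=O)C=CC1=O | intermediate (not isolated)
37 | target | CC1=CC[C@H]2C(C)(C)CCC[C@]2(C)[C@H]1C[C@@H](OS(=O)(=O)O)[C@H](C)CCC/C(C)=C/Cc1cc(O)ccc1O | target

**Step count**
Total steps: 21. Longest linear sequence: 15 (steps 1–11, 15, 19, 20, 21).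

**Steps most likely to fail**

Step 6. The exocyclic tertiary cation may lose a proton before the vinylsilane reaches it. The activated epoxide may also rearrange by hydride shift, or be opened at its secondary carbon.

The fallback sets out from 9 and returns at 10. The Lewis-acid treatment is used for the first ring only, and proton loss then gives the monocyclic isopropenyl alcohol F1. Iododesilylation with NIS in MeCN (retention) gives the Z-vinyl iodide F2.

A reductive Heck cyclisation (Pd(OAc)2, PPh3, HCO2Na, DMF, 80 °C) then forms the same C3–C4 bond. The alkenyl-palladium species adds 6-exo-trig to the isopropenyl group. The resulting neopentyl-palladium species has no β-hydrogen and is reduced by formate to the second methyl group, which gives 10.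

Step 15. Four things may go wrong:
- hydroboration of the hindered diene may be slow or unselective;
- the ate complex may form sluggishly;
- a ring carbon of the bicyclononane may migrate instead of C11;
- the deprotonation may lose selectivity if reagent and C13 are mismatched.

The fallback sets out from 16 (through 22) and 20, and returns at 26. Borane 22 is oxidised (NaOH, H2O2) to (−)-drimenol F3. Appel iodination (I2, PPh3, imidazole) gives the iodide F4, and t-BuLi exchange at −78 °C gives the primary alkyllithium F5. This is added to (2R)-2-methylpent-4-enal F6, made from 20 by Swern oxidation. Felkin–Anh addition should favour the 12,13-syn alcohol 26, and the epimer is removed by chromatography.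

Step 21. The secondary sulfate may solvolyse in the acidic cerium(IV) medium, or the quinone may be over-oxidised or dimerise.

The fallback sets out from 34 and returns at 37, with the order of events reversed:
- CAN converts 34 into the quinone alcohol F7;
- dithionite gives the hydroquinone alcohol F8;
- TBSCl and imidazole at 0 °C silylate only the two phenols, to give the bis-silyl ether F9;
- SO3·pyridine gives the sulfate F10;
- TBAF at 0 °C frees 37 under conditions to which the sulfate is inert.

**Further compounds**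
F1 | step 6 | (1S,2S,3S)-2-methyl-3-(prop-1-en-2-yl)-2-[(2Z)-3-(trimethylsilyl)prop-2-en-1-yl]cyclohexan-1-ol | C1CC[C@@H](C(C)=C)[C@](C)(C/C=C\[Si](C)(C)C)[C@H]1O
F2 | step 6 | (1S,2S,3S)-2-[(2Z)-3-iodoprop-2-en-1-yl]-2-methyl-3-(prop-1-en-2-yl)cyclohexan-1-ol | C1CC[C@@H](C(C)=C)[C@](C)(C/C=C\I)[C@H]1O
F3 | step 15 | (−)-drimenol | CC1=CC[C@H]2C(C)(C)CCC[C@]2(C)[C@H]1CO
F4 | step 15 | 11-iododrim-7-ene | CC1=CC[C@H]2C(C)(C)CCC[C@]2(C)[C@H]1CI
F5 | step 15 | drim-7-en-11-yllithium | CC1=CC[C@H]2C(C)(C)CCC[C@]2(C)[C@H]1C[Li]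
F6 | step 15 | (2R)-2-methylpent-4-enal | C=CC[C@@H](C)C=O
F7 | step 21 | quinone alcohol (34 with the arene oxidised to the 1,4-benzoquinone) | CC1=CC[C@H]2C(C)(C)CCC[C@]2(C)[C@H]1C[C@@H](O)[C@H](C)CCC/C(C)=C/CC1=CC(=O)C=CC1=O
F8 | step 21 | hydroquinone alcohol (desulfated target) | CC1=CC[C@H]2C(C)(C)CCC[C@]2(C)[C@H]1C[C@@H](O)[C@H](C)CCC/C(C)=C/Cc1cc(O)ccc1O
F9 | step 21 | bis(tert-butyldimethylsilyl) aryl ether of F8 | CC1=CC[C@H]2C(C)(C)CCC[C@]2(C)[C@H]1C[C@@H](O)[C@H](C)CCC/C(C)=C/Cc1cc(O[Si](C)(C)C(C)(C)C)ccc1O[Si](C)(C)C(C)(C)C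
F10 | step 21 | hydrogen sulfate of F9 | CC1=CC[C@H]2C(C)(C)CCC[C@]2(C)[C@H]1C[C@@H](OS(=O)(=O)O)[C@H](C)CCC/C(C)=C/Cc1cc(O[Si](C)(C)C(C)(C)C)ccc1O[Si](C)(C)C(C)(C)C
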